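The charge of L is small, and a small charge bounds a loss.

| flask | E | L | temperature | remark | time |
|---|---|---|---|---|---|
| north-east | 0.050 M | 0.0067 M | 25 °C | run made earlier |  |
| epsilon | 0.10 M | 0.0100 M | 45 °C |  | 30 h |
| gamma | 0.050 M | 0.0100 M | 25 °C |  | 30 h |

- north-east (time / h: X / %): 2.00: 2; 4.00: 9; 6.00: 11; 8.00: 22; 10.0: 22

(scatter of a reading: 2 percentage points)

- the earlier runs were read with a standard deviation of 2 percentage points
- on the list of suspects stand: E <-> J; D -> X; J <-> Q; D <-> G; E + L -> Z; E -> D
- the earlier runs do not show what temperature does; that part of a forecast is a guess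
- no earlier run changes the charge of L; that part of a forecast is a guess

1. which of the two ends with the higher amount of X, in percent of the E charged ("neither" if they lie within 2 percentage points) (epsilon / gamma / neither)
2. X at the end, in percent of the E charged, epsilon
3. X at the end, in percent of the E charged, gamma

The suspect step E + L → Z spends one L for each E, so the share of charged E that ends as Z is at most [L]/[E] at the start. That is 10.0 % in epsilon, and I call this ratio the L ceiling. It is a bound on a loss, so I read it as a floor under X: a flask whose remaining E has reached X holds at least 90.0 % X in epsilon and 80.0 % in gamma.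

I hold that floor against the pace of the one run on hand. The north-east run reads X at 22 % after 10.0 h, with a scatter of 2 percentage points. Held at that pace, gamma's 30 h at the same 25 °C give 66.0 %, less than its floor, so I expect gamma to stop on the clock, at or below that figure. Epsilon runs at 45 °C, and what that does is a guess; I guess that it finishes, and I commit to at least 90.0 % there, with epsilon ahead.

The forecast also names epsilon, with 78 % for epsilon and 50 % for gamma, and says of L that “it caps X at about 80 % in gamma (L/E = 0.20) and about 90 % in epsilon (L/E = 0.10)”. We differ here: the forecast reads the ratio as a cap on X, and I read it as a floor.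

The flasks give 94.7 % X in epsilon and 45.8 % in gamma, so epsilon leads.

    E ⇌ J (K = 2.10, k = 0.0910 /h, Ea = 91.0 kJ/mol, ΔH = −31.0 kJ/mol)
    D → X (k = 0.0580 /h, Ea = 110 kJ/mol)
    J ⇌ Q (K = 27.0, k = 0.0240 /h, Ea = 93.0 kJ/mol, ΔH = −78.0 kJ/mol)
    D ⇌ G (K = 1.00, k = 0.0930 /h, Ea = 100 kJ/mol, ΔH = 2.00 kJ/mol)
    E + L → Z (k = 8.40 /M/h, Ea = 52.0 kJ/mol)
    E → D (k = 0.410 /h, Ea = 100 kJ/mol)
    (constants at 25 °C)

Gamma ends at 45.8 %, below its floor of 80.0 %, and the time allowed and the loss of D to G, both ways, act together in that shortfall: with ten times the time gamma reaches 82.8 %, and without D ⇌ G it ends at 62.9 %. Epsilon ends above its floor of 90.0 %, with Z at 4.37 %, less than the ceiling of 10.0 %, E down to 0.0079 % and 56 % of the L charge remaining. The neighbour flask, epsilon with 0.040 M of L, has a ceiling of 40.0 % and a floor of 60.0 %; it holds 15.9 % Z and ends at 83.3 % X.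

The earlier runs and the new flask were computed for substances that don't exist, and the scatter is random.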